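**Retrosynthetic overview**
1. Target 19 ⇒ global deprotection of 17; the C11–O ester bond ⇒ Mitsunobu inversion of alcohol 15 with diacetylcaffeic acid 16.
2. Dihydropyranone (second ring) ⇒ organocatalytic formal hetero-Diels–Alder of α-alkoxy aldehyde 10 with vinylketene silyl acetal 13 (C4–C5 and O–C1 bonds, sets C5).
3. Aldehyde 10 ⇒ ozonolysis of vinyl-tetrahydrofuran 8; tetrahydrofuran (first ring) ⇒ Shi epoxidation of the E-alkene of dienol 6, then 5-exo epoxide opening by the C7 hydroxyl (sets C10, C11).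
4. Dienol 6 ⇒ phosphoric-acid-catalysed syn-alkoxyallylboration of (E)-hex-4-enal 4 with Z-boronate 3 (C6–C7 bond, sets C6, C7); 3 ⇐ allyl MOM ether 1.

Assumption: (E)-hex-4-enal, allyl methoxymethyl ether and (E)-3,4-diacetoxycinnamic acid are bought as catalogue compounds; chain numbering C1 (lactone C=O) to C12 (CH3) is used in the explanations.

**Step 1**
Reactants: 1 allyl methoxymethyl ether
Product: 3 2-[(2Z)-3-(methoxymethoxy)prop-2-en-1-yl]-4,4,5,5-tetramethyl-1,3,2-dioxaborolane, via lithio allyl ether 2 (not isolated)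
Conditions: s-BuLi, THF, −78 °C; i-PrOBpin, −78 → 0 °C; HCl·Et2O; distil
Reagents that add atoms: 2-isopropoxy-4,4,5,5-tetramethyl-1,3,2-dioxaborolane (i-PrOBpin), CC(C)OB1OC(C)(C)C(C)(C)O1
Why: α-Lithiation gives the O-chelated (Z)-alkoxyallyl anion, which is borylated at the γ-terminus (Hoffmann/Wuts-type alkoxyallylboronate synthesis), fixing the Z enol-ether geometry needed for syn transfer.

**Step 2**
Reactants: 3 (Z)-γ-(methoxymethoxy)allyl pinacol boronate (1.2 equiv); 4 (4E)-hex-4-enal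
Product: 6 (3R,4R,7E)-3-(methoxymethoxy)nona-1,7-dien-4-ol, via borate ester 5 (not isolated)
Conditions: (S)-TRIP (5 mol %), 4 Å MS, toluene, −30 °C; aq. NaHCO3 work-up
Reagents that add atoms: none
Why: Chiral phosphoric acid-catalysed allylboration (Antilla type) through a closed chair transition state, in which the Z-γ-alkoxy reagent gives the syn (threo) C6/C7 pair and (S)-TRIP directs attack to the Si face of the aldehyde (by analogy with the allyl/crotyl series), so C6 and C7 are the first stereocentres and come from achiral inputs.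

**Step 3**
Reactants: 6 (3R,4R,7E)-3-(methoxymethoxy)nona-1,7-dien-4-ol
Product: 8 (1R)-1-[(2S,5R)-5-[(1R)-1-(methoxymethoxy)prop-2-en-1-yl]oxolan-2-yl]ethan-1-ol, via epoxy alcohol 7 (not isolated)
Conditions: Shi ketone (D-fructose-derived, 30 mol %), Oxone, K2CO3, n-Bu4NHSO4, MeCN/DMM–aq. borate buffer (pH 10.5), 0 °C; then CSA (10 mol %), CH2Cl2, 0 °C → rt
Reagents that add atoms: Oxone (active component potassium peroxymonosulfate), [K+].[O-]S(=O)(=O)OO
Why: Shi asymmetric epoxidation is selective for the trans-disubstituted alkene over the vinyl group and gives the (R,R)-epoxide under catalyst control, and acid-promoted 5-exo-tet opening by the C7 hydroxyl inverts C10 to give the 2,5-cis-tetrahydrofuran with the C11 carbinol (R) still to be inverted.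

**Step 4**
Reactants: 8 vinyl tetrahydrofuran alcohol
Product: 10 (2S)-2-[(2R,5S)-5-[(1R)-1-hydroxyethyl]oxolan-2-yl]-2-(methoxymethoxy)acetaldehyde, via ozonide 9 (not isolated)
Conditions: O3, CH2Cl2, −78 °C; Me2S, −78 °C → rt; used crude
Reagents that add atoms: ozone, [O-][O+]=O
Why: Ozonolysis with reductive work-up cleaves the only remaining alkene to the α-alkoxy aldehyde without touching the stereocentres (used at once to avoid C6 epimerisation).

**Step 5**
Reactants: 11 methyl (2E)-but-2-enoate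
Product: 13 1-methoxy-1-(trimethylsilyloxy)buta-1,3-diene (C1 isomer mixture), via lithium dienolate 12 (not isolated)
Conditions: LDA, DMPU, THF, −78 °C; TMSCl; distil
Reagents that add atoms: chlorotrimethylsilane, C[Si](C)(C)Cl
Why: γ-Deprotonation of the crotonate and O-silylation of the extended enolate is the standard vinylketene silyl acetal synthesis.

**Step 6**
Reactants: 10 α-alkoxy aldehyde; 13 vinylketene silyl acetal (3 equiv)
Product: 15 (6R)-6-[(S)-[(2R,5S)-5-[(1R)-1-hydroxyethyl]oxolan-2-yl](methoxymethoxy)methyl]-5,6-dihydro-2H-pyran-2-one, via silyl ketal cycloadduct 14 (not isolated)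
Conditions: (S,S)-1-naphthyl-TADDOL (20 mol %), toluene, −60 → −30 °C; then TFA (cat.), CH2Cl2, 0 °C
Reagents that add atoms: none
Why: Proposed new method: a hydrogen-bond-donor (TADDOL)-catalysed formal hetero-Diels–Alder reaction of an unsubstituted vinylketene silyl acetal with an α-alkoxy aliphatic aldehyde, in which single-point H-bonding lowers the aldehyde LUMO, the γ-carbon of the s-cis diene attacks C=O in an asynchronous [4+2] (or aldol/silyl-transfer ring closure) so the ring alkene is necessarily cis and the silyl ketal collapses to the 5,6-dihydropyran-2-one on acid work-up, while attack anti to the C6–OMOM group (Felkin–Anh/Cornforth) reinforced by the matched catalyst antipode gives 5R; the closest known reaction type is the TADDOL-catalysed hetero-Diels–Alder of Brassard's and Rawal's dienes with aldehydes, and the vinylogous Mukaiyama aldol.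

**Step 7**
Reactants: 15 lactone alcohol; 16 (2E)-3-[3,4-bis(acetyloxy)phenyl]prop-2-enoic acid
Product: 17 (1S)-1-[(2S,5R)-5-[(S)-(methoxymethoxy)[(2R)-6-oxo-3,6-dihydro-2H-pyran-2-yl]methyl]oxolan-2-yl]ethyl (2E)-3-[3,4-bis(acetyloxy)phenyl]prop-2-enoate
Conditions: PPh3, DIAD, THF, 0 °C → rt
Reagents that add atoms: none
Why: Mitsunobu esterification proceeds by SN2 displacement of the oxyphosphonium, so the only free hydroxyl (C11) is acylated with inversion (R → S), turning the erythro epoxide-opening product into the required threo C10/C11 ester.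

**Step 8**
Reactants: 17 MOM/diacetate-protected ester
Product: 19 (1S)-1-[(2S,5R)-5-[(S)-hydroxy[(2R)-6-oxo-3,6-dihydro-2H-pyran-2-yl]methyl]oxolan-2-yl]ethyl (2E)-3-(3,4-dihydroxyphenyl)prop-2-enoate (target), via diacetate 18 (not isolated)
Conditions: Me2BBr, CH2Cl2, −78 °C; then MeOH, −78 °C → rt
Reagents that add atoms: none
Why: Bromodimethylborane cleaves the MOM acetal at −78 °C (Guindon acetal cleavage), and the HBr/MeOH formed on quenching transesterifies the two aryl acetates much faster than the hindered alkyl cinnamate or the lactone, releasing the target without touching any stereocentre.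

**Compound list**
1 | allyl methoxymethyl ether [3-(methoxymethoxy)prop-1-ene] | C=CCOCOC | starting material
2 | [(2Z)-3-(methoxymethoxy)prop-2-en-1-yl]lithium | [Li]C/C=C\OCOC | intermediate
3 | 2-[(2Z)-3-(methoxymethoxy)prop-2-en-1-yl]-4,4,5,5-tetramethyl-1,3,2-dioxaborolane | COCO/C=C\CB1OC(C)(C)C(C)(C)O1 | intermediate
4 | (4E)-hex-4-enal | C/C=C/CCC=O | starting material
5 | 2-{[(3R,4R,7E)-3-(methoxymethoxy)nona-1,7-dien-4-yl]oxy}-4,4,5,5-tetramethyl-1,3,2-dioxaborolane | C=C[C@@H](OCOC)[C@H](OB1OC(C)(C)C(C)(C)O1)CC/C=C/C | intermediate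
6 | (3R,4R,7E)-3-(methoxymethoxy)nona-1,7-dien-4-ol | C=C[C@@H](OCOC)[C@H](O)CC/C=C/C | intermediate
7 | (3R,4R)-3-(methoxymethoxy)-6-[(2R,3R)-3-methyloxiran-2-yl]hex-1-en-4-ol | C=C[C@@H](OCOC)[C@H](O)CC[C@H]1O[C@@H]1C | intermediate
8 | (1R)-1-[(2S,5R)-5-[(1R)-1-(methoxymethoxy)prop-2-en-1-yl]oxolan-2-yl]ethan-1-ol | C[C@@H](O)[C@@H]1CC[C@H]([C@H](OCOC)C=C)O1 | intermediate
9 | (1R)-1-[(2S,5R)-5-[(S)-(methoxymethoxy)(1,2,4-trioxolan-3-yl)methyl]oxolan-2-yl]ethan-1-ol (trioxolane C3 epimers) | C[C@@H](O)[C@@H]1CC[C@H]([C@H](OCOC)C2OCOO2)O1 | intermediate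
10 | (2S)-2-[(2R,5S)-5-[(1R)-1-hydroxyethyl]oxolan-2-yl]-2-(methoxymethoxy)acetaldehyde | C[C@@H](O)[C@@H]1CC[C@H]([C@H](OCOC)C=O)O1 | intermediate
11 | methyl (2E)-but-2-enoate | C/C=C/C(=O)OC | starting material
12 | lithium 1-methoxybuta-1,3-dien-1-olate | C=CC=C(OC)O[Li] | intermediate
13 | 1-methoxy-1-(trimethylsilyloxy)buta-1,3-diene (C1 isomer mixture) | C=CC=C(OC)O[Si](C)(C)C | intermediate
14 | (1R)-1-[(2S,5R)-5-[(S)-(methoxymethoxy)[(2R)-6-methoxy-6-(trimethylsilyloxy)-3,6-dihydro-2H-pyran-2-yl]methyl]oxolan-2-yl]ethan-1-ol (ketal epimers) | C[C@@H](O)[C@@H]1CC[C@H]([C@H](OCOC)[C@H]2CC=CC(OC)(O[Si](C)(C)C)O2)O1 | intermediate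
15 | (6R)-6-[(S)-[(2R,5S)-5-[(1R)-1-hydroxyethyl]oxolan-2-yl](methoxymethoxy)methyl]-5,6-dihydro-2H-pyran-2-one | C[C@@H](O)[C@@H]1CC[C@H]([C@H](OCOC)[C@H]2CC=CC(=O)O2)O1 | intermediate
16 | (2E)-3-[3,4-bis(acetyloxy)phenyl]prop-2-enoic acid | CC(=O)Oc1ccc(/C=C/C(=O)O)cc1OC(C)=O | starting material
17 | (1S)-1-[(2S,5R)-5-[(S)-(methoxymethoxy)[(2R)-6-oxo-3,6-dihydro-2H-pyran-2-yl]methyl]oxolan-2-yl]ethyl (2E)-3-[3,4-bis(acetyloxy)phenyl]prop-2-enoate | C[C@H](OC(=O)/C=C/c1ccc(OC(C)=O)c(OC(C)=O)c1)[C@@H]1CC[C@H]([C@H](OCOC)[C@H]2CC=CC(=O)O2)O1 | intermediate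
18 | (1S)-1-[(2S,5R)-5-[(S)-hydroxy[(2R)-6-oxo-3,6-dihydro-2H-pyran-2-yl]methyl]oxolan-2-yl]ethyl (2E)-3-[3,4-bis(acetyloxy)phenyl]prop-2-enoate | C[C@H](OC(=O)/C=C/c1ccc(OC(C)=O)c(OC(C)=O)c1)[C@@H]1CC[C@H]([C@H](O)[C@H]2CC=CC(=O)O2)O1 | intermediate
19 | (1S)-1-[(2S,5R)-5-[(S)-hydroxy[(2R)-6-oxo-3,6-dihydro-2H-pyran-2-yl]methyl]oxolan-2-yl]ethyl (2E)-3-(3,4-dihydroxyphenyl)prop-2-enoate | C[C@H](OC(=O)/C=C/c1ccc(O)c(O)c1)[C@@H]1CC[C@H]([C@H](O)[C@H]2CC=CC(=O)O2)O1 | target

**Count**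
Total steps: 8. Longest linear sequence: 7 (steps 1, 2, 3, 4, 6, 7, 8).

**Steps most likely to fail**

Step 6 (the proposed hetero-Diels–Alder) may give the open-chain E-configured vinylogous aldol product, which cannot lactonise, or poor facial control. The fallback uses known chemistry, sets out from 10 and comes back at 15. Aldehyde 10 undergoes a Lewis-acid hetero-Diels–Alder reaction with commercial (E)-1-methoxybuta-1,3-diene under Jacobsen's tridentate Schiff-base chromium(III) catalyst (antipode matched with the Felkin preference) to give (1R)-1-[(2S,5R)-5-[(S)-(methoxymethoxy)[(2R)-6-methoxy-3,6-dihydro-2H-pyran-2-yl]methyl]oxolan-2-yl]ethan-1-ol F1. Hydrolysis of the methyl acetal (PPTS, aqueous acetone, MOM retained) gives the lactol (1R)-1-[(2S,5R)-5-[(S)-[(2R)-6-hydroxy-3,6-dihydro-2H-pyran-2-yl](methoxymethoxy)methyl]oxolan-2-yl]ethan-1-ol F2. MnO2 then oxidises the allylic lactol selectively (the C11 carbinol is not allylic) to lactone 15.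

Step 2 may give insufficient ee or syn/anti ratio with an unbranched aliphatic aldehyde and a γ-alkoxy reagent. The fallback replaces catalyst control by Brown's reagent control, sets out from 1 and 4 and comes back at 6. Lithio ether 2 (from 1 as in step 1) is trapped with (−)-B-methoxydiisopinocampheylborane and then BF3·OEt2 to give [(2Z)-3-(methoxymethoxy)prop-2-en-1-yl]bis[(1R,2S,3R,5R)-isopinocampheyl]borane F3. This adds to 4 at −78 °C (Si face, syn) to give the borinate of 6, [(3R,4R,7E)-3-(methoxymethoxy)nona-1,7-dien-4-yl] diisopinocampheylborinate F4, and NaOH/H2O2 work-up releases 6.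

Step 8 may be incomplete or erode the lactone or the alkyl cinnamate during the acidic methanolysis of the aryl acetates. The fallback changes the protecting-group plan so that one acetal cleavage frees everything; it sets out from 15 and comes back at 19. Caffeic acid with MOMCl/i-Pr2NEt gives methoxymethyl (2E)-3-[3,4-bis(methoxymethoxy)phenyl]prop-2-enoate F5, and LiOH gives (2E)-3-[3,4-bis(methoxymethoxy)phenyl]prop-2-enoic acid F6. Mitsunobu coupling of 15 with F6 (PPh3, DIAD) gives the tris-MOM ester (1S)-1-[(2S,5R)-5-[(S)-(methoxymethoxy)[(2R)-6-oxo-3,6-dihydro-2H-pyran-2-yl]methyl]oxolan-2-yl]ethyl (2E)-3-[3,4-bis(methoxymethoxy)phenyl]prop-2-enoate F7. Me2BBr at −78 °C with a MeOH/NaHCO3 quench removes all three MOM groups to give 19.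

**Further compounds**
F1 | step 6 | (1R)-1-[(2S,5R)-5-[(S)-(methoxymethoxy)[(2R)-6-methoxy-3,6-dihydro-2H-pyran-2-yl]methyl]oxolan-2-yl]ethan-1-ol (acetal epimers) | C[C@@H](O)[C@@H]1CC[C@H]([C@H](OCOC)[C@H]2CC=CC(OC)O2)O1
F2 | step 6 | (1R)-1-[(2S,5R)-5-[(S)-[(2R)-6-hydroxy-3,6-dihydro-2H-pyran-2-yl](methoxymethoxy)methyl]oxolan-2-yl]ethan-1-ol (lactol epimers) | C[C@@H](O)[C@@H]1CC[C@H]([C@H](OCOC)[C@H]2CC=CC(O)O2)O1
F3 | step 2 | [(2Z)-3-(methoxymethoxy)prop-2-en-1-yl]bis[(1R,2S,3R,5R)-2,6,6-trimethylbicyclo[3.1.1]heptan-3-yl]borane | COCO/C=C\CB([C@@H]1C[C@@H]2C[C@@H](C2(C)C)[C@H]1C)[C@@H]1C[C@@H]2C[C@@H](C2(C)C)[C@H]1C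
F4 | step 2 | [(3R,4R,7E)-3-(methoxymethoxy)nona-1,7-dien-4-yl] bis[(1R,2S,3R,5R)-2,6,6-trimethylbicyclo[3.1.1]heptan-3-yl]borinate | C=C[C@@H](OCOC)[C@H](OB([C@@H]1C[C@@H]2C[C@@H](C2(C)C)[C@H]1C)[C@@H]1C[C@@H]2C[C@@H](C2(C)C)[C@H]1C)CC/C=C/C
F5 | step 8 | methoxymethyl (2E)-3-[3,4-bis(methoxymethoxy)phenyl]prop-2-enoate | COCOC(=O)/C=C/c1ccc(OCOC)c(OCOC)c1
F6 | step 8 | (2E)-3-[3,4-bis(methoxymethoxy)phenyl]prop-2-enoic acid | OC(=O)/C=C/c1ccc(OCOC)c(OCOC)c1
F7 | step 8 | (1S)-1-[(2S,5R)-5-[(S)-(methoxymethoxy)[(2R)-6-oxo-3,6-dihydro-2H-pyran-2-yl]methyl]oxolan-2-yl]ethyl (2E)-3-[3,4-bis(methoxymethoxy)phenyl]prop-2-enoate | C[C@H](OC(=O)/C=C/c1ccc(OCOC)c(OCOC)c1)[C@@H]1CC[C@H]([C@H](OCOC)[C@H]2CC=CC(=O)O2)O1
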